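Carbon numbers C1–C15 are the germacrane numbers of the target and are used for every intermediate. In the target SMILES, O[C@H]1 is C8. Then follow C9, C10 (bearing C14), C1, C2, C3, C4 (bearing C15), C5, C6, the ring O, C12, C11 (bearing C13) and C7.

## Analysis of the target

- Compound 26 is a germacranolide. It has a carbocycle C1–C10, C14 on C10, C15 on C4, and a lactone built from O–C6, C7=C11 and C12(=O), with C13 on C11.
- The ten-membered ring is fused along C6–C7 to a γ-alkylidene butenolide, so the enol-lactone double bond C5=C6 is itself a ring bond.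
- Both ring double bonds are cis along the ring path (C4 cis to C7, C9 cis to C2). For C5=C6 this is the E geometry that open-chain alkylidene butenolides avoid. C7=C11 is tetrasubstituted with four different carbon groups.
- The stereocentres are C2 (S), C4 (R, tertiary carbinol) and C8 (S). C2–OAc and C4–OH are 1,3-syn. C8 is insulated from both by C1=C10 and cannot be relayed from them.
- Every second ring carbon carries oxygen (C2, C4, C6, C8). The segments C8–C9–C10(C14)=C1–C2 and C2–C3–C4(C15)=C5–C6 are two copies of one five-carbon unit.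
- The sensitive groups are:
  - the angelate, which can isomerise from Z to E;
  - the 13-acetate, an allylic and vinylogous leaving group;
  - the tertiary allylic alcohol;
  - the base- and nucleophile-sensitive dienolide;
  - five oxygens in three different acylation states.
- The hard part is to close a strained medium ring that holds the E enol lactone, without a long protecting-group campaign.
- The route exploits the C6–C7 bond. It belongs to both rings and joins two natural acceptor carbons: C6, a carbonyl carbon, and C7, the β-carbon of the C12 ester.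

## Retrosynthetic reasoning

**C14–O, 26 to 24.** The free primary alcohol is removed first. A Riley oxidation of the C10 methyl group of 24 needs no protecting group at C14. Its ene/[2,3] mechanism places the new CH2OH trans to C2 whatever the starting geometry. The ring may therefore be built with the easily made ring-trans C1=C10 bond.

**C5=C6 and C4–OH, 24 to 22.** The unit C4(OH)–C5=C6–O is the product of a vinylogous eliminative opening of a 4,5-epoxide by the γ-carbanion at C6. This moves the tertiary carbinol problem to a trisubstituted epoxide. It also lets the ring, not an open-chain preference, fix the E geometry of C5=C6. Epoxy lactone 22 is an isomer of 24, so no redox step is needed.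

**C6–C7 and O–C12, 22 to 19 (key cut).** Both rings are opened at once. C6 becomes the aldehyde of an epoxy aldehyde, and C7 becomes the bromide-bearing β-carbon of an acrylate whose ester is cis to the bromide. Both carbons are acceptors, so the forward step needs polarity reversal at C7. The precursor 19 is acyclic, already fully acylated, and has no stereocentre at C6 to control. Cutting elsewhere would require a preformed E-alkylidene butenolide, which is not accessible in open-chain form.

**Epoxide, 19 to 16 through 18 and 17.** The epoxy aldehyde goes back to the E enal 16. Reduction, reagent-controlled epoxidation of the allylic alcohol and re-oxidation set C4 absolutely. C5 is set as well but is erased later.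

**C2–C3 and C8–C9, 16 to 14 to 8.** The two identical five-carbon units are removed one after the other as dienol ether 10, made from 9. Each vinylogous aldol step forms one carbinol carbon (C2, then C8), one E-trisubstituted double bond and the next aldehyde. Both aldehydes must be attacked on the Si face, so one catalyst serves twice. Each new hydroxyl is acylated at once, C8 with 12 and C2 as the acetate. This is why no protecting group is needed.

**C7=C11, 8 to 3 to 1 and 5.** The tetrasubstituted double bond is taken back to an alkyne. An anti dihalogenation of ynoate 3 gives 4 and fixes Br cis to the ester. A halogen-selective coupling with 5 brings in C13. Ynoate 3 comes from acetal 1 by carboxylation.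

## Alternatives that were turned down

**Alternative 1: ring-closing metathesis at C1=C10 (the textbook cut).**
- Forward key step: a ruthenium carbene closes diene A1, which already holds the alkylidene butenolide.
- An open-chain aldol–elimination gives the Z-alkylidene isomer, in which the two olefinic arms point away from each other. The E isomer A1 is therefore not available selectively.
- The closure must form a trisubstituted double bond in a ten-membered ring from a 1,1-disubstituted allylic ether and an allylic acetate. Both are deactivated, so dimerisation should win.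
- C14 would also need a protecting group.

**Alternative 2: allylchromium closure at C6–C7, the classical germacranolide ring closure.**
- Forward key step: the 2-(bromomethyl)acrylate A2 adds through C7 to the C6 aldehyde and lactonises to the α-methylene lactone A3.
- The bond is the same as in the chosen route, but the oxidation pattern is wrong. A3 has H7 and C11=C13.
- Reaching C7=C11 with an oxygen at C13 needs removal of a non-acidic hydrogen next to the C8 ester, plus an allylic oxidation among five other allylic sites. This costs more steps than the closure saves.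

**Alternative 3: anionic oxy-Cope ring expansion (C8–C9 formed, a temporary C1–C6 bond broken).**
- Forward key step: the alkoxide of divinylcyclohexenol A4 rearranges to cyclodecadienone A5.
- The ring is gained in one step, but the six-membered precursor offers no place for the C2 oxygen. A 3,5-dioxygenated cyclohexanone would eliminate.
- C4=C5 emerges conjugated with the ketone, and C11–C13 must still be attached at C7 of a β-alkoxy ketone.
- The way from A5 to the target is longer than the whole chosen route.

Key step: step 14

**Assumptions**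
- The oxazaborolidinone derived from N-tosyl-D-tryptophan is taken to direct 10 to the Si face of both aldehydes. If the sense is the opposite, the L-tryptophan catalyst is used and nothing else changes.
- C6 of 21, 22, F1 and F7 is expected as a mixture of epimers. It is left open in the SMILES because step 15 erases it.

## Route

Step 1
Reactants: 1 3,3-diethoxyprop-1-yne
Product: 3 methyl 4,4-diethoxybut-2-ynoate, via lithium acetylide 2 (not isolated)
Conditions: n-BuLi, THF, −78 °C; then ClCO2Me, −78 to 0 °C
Reagents that add atoms: methyl chloroformate, COC(=O)Cl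
Why: Deprotonation of the terminal alkyne and C-acylation of 2 by the chloroformate is a standard ynoate synthesis; it joins C12 to C11 while the acetal masks C8 as the later aldehyde.

Step 2
Reactants: 3 methyl 4,4-diethoxybut-2-ynoate
Product: 4 methyl (E)-3-bromo-4,4-diethoxy-2-iodobut-2-enoate
Conditions: IBr, CH2Cl2, −20 °C to rt, dark
Reagents that add atoms: iodine monobromide, BrI
Why: Anti halogen addition to an alkyne; bromide should end at the conjugate carbon C7 and iodine at the α-carbon C11, which fixes Br cis to the ester and gives two halogens of different reactivity.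

Step 3
Reactants: 4 methyl (E)-3-bromo-4,4-diethoxy-2-iodobut-2-enoate; 5 (tributylstannyl)methanol
Product: 6 methyl (Z)-3-bromo-4,4-diethoxy-2-(hydroxymethyl)but-2-enoate
Conditions: Pd(PPh3)4 (5 mol %), CuI (10 mol %), DMF, 40 °C
Reagents that add atoms: none
Why: Stille coupling; zerovalent palladium inserts into C–I much faster than into C–Br and the coupling goes with retention, so C13 is placed cis to C8 and the C7–Br bond is kept for step 14.

Step 4
Reactants: 6 methyl (Z)-3-bromo-4,4-diethoxy-2-(hydroxymethyl)but-2-enoate
Product: 7 methyl (Z)-2-(acetoxymethyl)-3-bromo-4,4-diethoxybut-2-enoate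
Conditions: Ac2O, pyridine, CH2Cl2, 0 °C to rt
Reagents that add atoms: acetic anhydride, CC(=O)OC(C)=O
Why: Plain acetylation installs the final 13-acetate; it must precede the unmasking of C8, because a free hydroxymethyl group cis to an aldehyde would cyclise and dehydrate.

Step 5
Reactants: 7 methyl (Z)-2-(acetoxymethyl)-3-bromo-4,4-diethoxybut-2-enoate
Product: 8 methyl (Z)-2-(acetoxymethyl)-3-bromo-4-oxobut-2-enoate
Conditions: CF3CO2H, H2O, CH2Cl2, 0 °C
Reagents that add atoms: water, O
Why: Acid hydrolysis of the acetal; the esters survive cold aqueous acid and the fully substituted double bond has no easy path for geometric scrambling.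

Step 6
Reactants: 9 3-methylbut-2-enal
Product: 10 (E)-tert-butyldimethyl[(3-methylbuta-1,3-dien-1-yl)oxy]silane
Conditions: TBSOTf, Et3N, CH2Cl2, 0 °C
Reagents that add atoms: tert-butyldimethylsilyl triflate, CC(C)(C)[Si](C)(C)OS(=O)(=O)C(F)(F)F
Why: Soft enolisation: O-silylation of the enal followed by γ-deprotonation gives the 1-silyloxydiene, the single five-carbon unit used in steps 7 and 9.

Step 7
Reactants: 8 methyl (Z)-2-(acetoxymethyl)-3-bromo-4-oxobut-2-enoate; 10 (E)-tert-butyldimethyl[(3-methylbuta-1,3-dien-1-yl)oxy]silane
Product: 11 methyl (2Z,4S,6E)-2-(acetoxymethyl)-3-bromo-4-hydroxy-6-methyl-8-oxoocta-2,6-dienoate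
Conditions: oxazaborolidinone from N-tosyl-D-tryptophan and PhBCl2 (30 mol %), i-PrOH, EtCN, −78 °C
Reagents that add atoms: none
Why: Catalytic enantioselective vinylogous Mukaiyama aldol reaction; the boron Lewis acid binds the aldehyde and the diene attacks with its terminal CH2 (C9) on the Si face, which sets C8 (S). The s-trans diene gives the E enal and isopropanol takes up the silyl group.

Step 8
Reactants: 11 methyl (2Z,4S,6E)-2-(acetoxymethyl)-3-bromo-4-hydroxy-6-methyl-8-oxoocta-2,6-dienoate; 12 angelic acid
Product: 14 methyl (2Z,4S,6E)-2-(acetoxymethyl)-4-(angeloyloxy)-3-bromo-6-methyl-8-oxoocta-2,6-dienoate, via angeloyl chloride 13 (not isolated)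
Conditions: 12, 1-chloro-N,N,2-trimethylprop-1-enylamine, CH2Cl2, 0 °C; then 11, pyridine, 0 °C to rt
Reagents that add atoms: none
Why: The acid chloride is made under neutral conditions that should keep the Z geometry, and the acylation needs only a weak base in the cold, which spares the δ-acyloxy enal from vinylogous elimination; C8 is untouched.

Step 9
Reactants: 14 methyl (2Z,4S,6E)-2-(acetoxymethyl)-4-(angeloyloxy)-3-bromo-6-methyl-8-oxoocta-2,6-dienoate; 10 (E)-tert-butyldimethyl[(3-methylbuta-1,3-dien-1-yl)oxy]silane
Product: 15 methyl (2Z,4S,6E,8S,10E)-2-(acetoxymethyl)-4-(angeloyloxy)-3-bromo-8-hydroxy-6,10-dimethyl-12-oxododeca-2,6,10-trienoate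
Conditions: oxazaborolidinone from N-tosyl-D-tryptophan and PhBCl2 (30 mol %), i-PrOH, EtCN, −78 °C
Reagents that add atoms: none
Why: Second pass of the same vinylogous Mukaiyama aldol reaction with the same catalyst; Si-face attack of C3 on the C2 aldehyde sets C2 (S) under catalyst control (C8 is too remote to interfere) and delivers C4=C5 (E) and the C6 aldehyde.

Step 10
Reactants: 15 methyl (2Z,4S,6E,8S,10E)-2-(acetoxymethyl)-4-(angeloyloxy)-3-bromo-8-hydroxy-6,10-dimethyl-12-oxododeca-2,6,10-trienoate
Product: 16 methyl (2Z,4S,6E,8S,10E)-8-acetoxy-2-(acetoxymethyl)-4-(angeloyloxy)-3-bromo-6,10-dimethyl-12-oxododeca-2,6,10-trienoate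
Conditions: Ac2O, pyridine, CH2Cl2, 0 °C
Reagents that add atoms: acetic anhydride, CC(=O)OC(C)=O
Why: Acetylation of the only free hydroxyl installs the final 2-acetate; pyridine is too weak a base to enolise the enal.

Step 11
Reactants: 16 methyl (2Z,4S,6E,8S,10E)-8-acetoxy-2-(acetoxymethyl)-4-(angeloyloxy)-3-bromo-6,10-dimethyl-12-oxododeca-2,6,10-trienoate
Product: 17 methyl (2Z,4S,6E,8S,10E)-8-acetoxy-2-(acetoxymethyl)-4-(angeloyloxy)-3-bromo-12-hydroxy-6,10-dimethyldodeca-2,6,10-trienoate
Conditions: NaBH4, CeCl3·7H2O, MeOH, −78 °C
Reagents that add atoms: none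
Why: Luche reduction gives clean 1,2-reduction of the enal; the four esters and the bromoacrylate are inert at this temperature.

Step 12
Reactants: 17 methyl (2Z,4S,6E,8S,10E)-8-acetoxy-2-(acetoxymethyl)-4-(angeloyloxy)-3-bromo-12-hydroxy-6,10-dimethyldodeca-2,6,10-trienoate
Product: 18 methyl (2Z,4S,6E,8S,10R,11R)-8-acetoxy-2-(acetoxymethyl)-4-(angeloyloxy)-3-bromo-10,11-epoxy-12-hydroxy-6,10-dimethyldodeca-2,6-dienoate
Conditions: Ti(OiPr)4 (10 mol %), D-(−)-diethyl tartrate (12 mol %), t-BuOOH, 4 Å molecular sieves, CH2Cl2, −20 °C
Reagents that add atoms: tert-butyl hydroperoxide, CC(C)(C)OO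
Why: Sharpless asymmetric epoxidation; only C4=C5 is part of an allylic alcohol, and the D-tartrate delivers oxygen to the face of the E-trisubstituted olefin that gives C4 (R) and C5 (R). The C4–O bond made here is the one kept in the target.

Step 13
Reactants: 18 methyl (2Z,4S,6E,8S,10R,11R)-8-acetoxy-2-(acetoxymethyl)-4-(angeloyloxy)-3-bromo-10,11-epoxy-12-hydroxy-6,10-dimethyldodeca-2,6-dienoate
Product: 19 methyl (2Z,4S,6E,8S,10R,11S)-8-acetoxy-2-(acetoxymethyl)-4-(angeloyloxy)-3-bromo-10,11-epoxy-6,10-dimethyl-12-oxododeca-2,6-dienoate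
Conditions: Dess–Martin periodinane, CH2Cl2, 0 °C to rt
Reagents that add atoms: none
Why: Dess–Martin oxidation of the primary epoxy alcohol under nearly neutral conditions; no stereocentre is touched (the C5 descriptor changes only through priorities).

Step 14
Reactants: 19 methyl (2Z,4S,6E,8S,10R,11S)-8-acetoxy-2-(acetoxymethyl)-4-(angeloyloxy)-3-bromo-10,11-epoxy-6,10-dimethyl-12-oxododeca-2,6-dienoate
Product: 22 (2S,4R,5R,8S)-2,13-diacetoxy-8-angeloyloxy-4,5-epoxygermacra-1(10)E,7(11)-dien-12,6-olide (C6 epimers), via alkenylchromium species 20 (not isolated), via chromium alkoxide 21 (not isolated)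
Conditions: CrCl2 (10 equiv), NiCl2 (10 mol %), DMSO–THF, rt, slow addition of 19 (final 2 mM)
Reagents that add atoms: none
Why: Nozaki–Hiyama–Kishi reaction run as a macrocyclisation: zerovalent nickel, made in situ by divalent chromium, inserts into the ester-activated C7–Br bond, and transmetalation gives the trivalent alkenylchromium 20, so the β-carbon of the acrylate becomes a nucleophile. Its 1,2-addition to the C6 aldehyde forms C6–C7 and closes the ten-membered ring (10-exo-trig) to give 21. The alkoxide oxygen of 21 sits cis to the methyl ester across C7=C11 and should acylate at once (5-exo-trig), closing the butenolide and expelling methoxide, which also makes the closure irreversible and outruns a Payne-type migration of the epoxide. The closest known reaction type is the formation of butenolides from cis-β-haloacrylates and aldehydes under the same conditions, together with chromium-mediated closures of ten-membered germacrane rings at this same bond. The double-bond geometry at C7=C11 is carried over with retention from 19, so only C6 and not C8 can reach C12. C6 is the only new stereocentre; it is not controlled and need not be, since step 15 makes it trigonal. The step needs chemoselectivity for the aldehyde over four esters, the epoxide and three allylic esters, which the low basicity and aldehyde preference of organochromium reagents secure, and it needs ring closure to beat oligomerisation, which slow addition and the two E-configured units of the chain should favour.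

Step 15
Reactants: 22 (2S,4R,5R,8S)-2,13-diacetoxy-8-angeloyloxy-4,5-epoxygermacra-1(10)E,7(11)-dien-12,6-olide (C6 epimers)
Product: 24 (2S,4R,8S)-2,13-diacetoxy-8-angeloyloxy-4-hydroxygermacra-1(10)E,5E,7(11)-trien-12,6-olide (ring-trans C1=C10), via oxidofuran anion 23 (not isolated)
Conditions: DBU (0.2 equiv), CH2Cl2, −20 °C
Reagents that add atoms: none
Why: Vinylogous E1cB opening of the epoxide: loss of the acidic γ-hydrogen H6 gives the aromatic anion 23, which pushes out the C5–O bond and leaves the C4–O bond and its configuration untouched. The ring allows only the isomer with C4 cis to C7 (5E), and the same opening with retention of a 13-acetate is known for 4,5-epoxy-7(11)-en-12,6-olides.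

Step 16
Reactants: 24 (2S,4R,8S)-2,13-diacetoxy-8-angeloyloxy-4-hydroxygermacra-1(10)E,5E,7(11)-trien-12,6-olide (ring-trans C1=C10)
Product: 26 (2S,4R,8S)-2,13-diacetoxy-8-angeloyloxy-4,14-dihydroxygermacra-1(10)E,5E,7(11)-trien-12,6-olide (ring-cis C1=C10; CNP0165707.1), via allylic seleninic acid 25 (not isolated)
Conditions: SeO2 (0.3 equiv), t-BuOOH, CH2Cl2, 0 °C to rt
Reagents that add atoms: tert-butyl hydroperoxide, CC(C)(C)OO
Why: Riley oxidation: ene reaction at the only electron-neutral olefin gives 25 (Se on C1, C10=C14), and its [2,3]-shift returns the double bond to C1=C10 with CH2OH trans to C2, which turns the ring-trans into the ring-cis olefin. This geometric switch is known for ring-trans 1(10)-unsaturated germacranolides; the other olefins are electron-poor or lack allylic hydrogen.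

## Compound list

1 | 3,3-diethoxyprop-1-yne | C#CC(OCC)OCC | starting material
2 | lithium 3,3-diethoxyprop-1-yn-1-ide | [Li]C#CC(OCC)OCC | intermediate (not isolated)
3 | methyl 4,4-diethoxybut-2-ynoate | COC(=O)C#CC(OCC)OCC | intermediate
4 | methyl (E)-3-bromo-4,4-diethoxy-2-iodobut-2-enoate | COC(=O)/C(I)=C(\Br)C(OCC)OCC | intermediate
5 | (tributylstannyl)methanol | CCCC[Sn](CCCC)(CCCC)CO | starting material
6 | methyl (Z)-3-bromo-4,4-diethoxy-2-(hydroxymethyl)but-2-enoate | COC(=O)/C(CO)=C(\Br)C(OCC)OCC | intermediate
7 | methyl (Z)-2-(acetoxymethyl)-3-bromo-4,4-diethoxybut-2-enoate | COC(=O)/C(COC(C)=O)=C(\Br)C(OCC)OCC | intermediate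
8 | methyl (Z)-2-(acetoxymethyl)-3-bromo-4-oxobut-2-enoate | COC(=O)/C(COC(C)=O)=C(\Br)C=O | intermediate
9 | 3-methylbut-2-enal | CC(C)=CC=O | starting material
10 | (E)-tert-butyldimethyl[(3-methylbuta-1,3-dien-1-yl)oxy]silane | C=C(C)/C=C/O[Si](C)(C)C(C)(C)C | intermediate
11 | methyl (2Z,4S,6E)-2-(acetoxymethyl)-3-bromo-4-hydroxy-6-methyl-8-oxoocta-2,6-dienoate | COC(=O)/C(COC(C)=O)=C(\Br)[C@@H](O)C/C(C)=C/C=O | intermediate
12 | angelic acid, (Z)-2-methylbut-2-enoic acid | C/C=C(/C)C(=O)O | starting material
13 | angeloyl chloride | C/C=C(/C)C(=O)Cl | intermediate (not isolated)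
14 | methyl (2Z,4S,6E)-2-(acetoxymethyl)-4-(angeloyloxy)-3-bromo-6-methyl-8-oxoocta-2,6-dienoate | COC(=O)/C(COC(C)=O)=C(\Br)[C@@H](OC(=O)/C(C)=C\C)C/C(C)=C/C=O | intermediate
15 | methyl (2Z,4S,6E,8S,10E)-2-(acetoxymethyl)-4-(angeloyloxy)-3-bromo-8-hydroxy-6,10-dimethyl-12-oxododeca-2,6,10-trienoate | COC(=O)/C(COC(C)=O)=C(\Br)[C@@H](OC(=O)/C(C)=C\C)C/C(C)=C/[C@@H](O)C/C(C)=C/C=O | intermediate
16 | methyl (2Z,4S,6E,8S,10E)-8-acetoxy-2-(acetoxymethyl)-4-(angeloyloxy)-3-bromo-6,10-dimethyl-12-oxododeca-2,6,10-trienoate | COC(=O)/C(COC(C)=O)=C(\Br)[C@@H](OC(=O)/C(C)=C\C)C/C(C)=C/[C@@H](OC(C)=O)C/C(C)=C/C=O | intermediate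
17 | methyl (2Z,4S,6E,8S,10E)-8-acetoxy-2-(acetoxymethyl)-4-(angeloyloxy)-3-bromo-12-hydroxy-6,10-dimethyldodeca-2,6,10-trienoate | COC(=O)/C(COC(C)=O)=C(\Br)[C@@H](OC(=O)/C(C)=C\C)C/C(C)=C/[C@@H](OC(C)=O)C/C(C)=C/CO | intermediate
18 | methyl (2Z,4S,6E,8S,10R,11R)-8-acetoxy-2-(acetoxymethyl)-4-(angeloyloxy)-3-bromo-10,11-epoxy-12-hydroxy-6,10-dimethyldodeca-2,6-dienoate | COC(=O)/C(COC(C)=O)=C(\Br)[C@@H](OC(=O)/C(C)=C\C)C/C(C)=C/[C@@H](OC(C)=O)C[C@@]1(C)O[C@@H]1CO | intermediate
19 | methyl (2Z,4S,6E,8S,10R,11S)-8-acetoxy-2-(acetoxymethyl)-4-(angeloyloxy)-3-bromo-10,11-epoxy-6,10-dimethyl-12-oxododeca-2,6-dienoate | COC(=O)/C(COC(C)=O)=C(\Br)[C@@H](OC(=O)/C(C)=C\C)C/C(C)=C/[C@@H](OC(C)=O)C[C@@]1(C)O[C@@H]1C=O | intermediate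
20 | alkenyl-CrCl2 species (CrCl2 on C7 in place of Br of 19) | COC(=O)/C(COC(C)=O)=C(\[Cr](Cl)Cl)[C@@H](OC(=O)/C(C)=C\C)C/C(C)=C/[C@@H](OC(C)=O)C[C@@]1(C)O[C@@H]1C=O | intermediate (not isolated)
21 | ten-membered C6–O–CrCl2 alkoxide with the methyl ester still in place | C/C=C(/C)C(=O)O[C@H]1C/C(C)=C/[C@@H](OC(C)=O)C[C@@]2(C)O[C@@H]2C(O[Cr](Cl)Cl)/C1=C(/COC(C)=O)C(=O)OC | intermediate (not isolated)
22 | (2S,4R,5R,8S)-2,13-diacetoxy-8-angeloyloxy-4,5-epoxygermacra-1(10)E,7(11)-dien-12,6-olide (C6 epimers) | C/C=C(/C)C(=O)O[C@H]1C/C(C)=C/[C@@H](OC(C)=O)C[C@@]3(C)O[C@@H]3C2OC(=O)C(COC(C)=O)=C21 | intermediate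
23 | 2-oxidofuran anion of 22 (protonated DBU as counter-ion) | C/C=C(/C)C(=O)O[C@H]1C/C(C)=C/[C@@H](OC(C)=O)C[C@@]3(C)O[C@@H]3c2oc([O-])c(COC(C)=O)c21.C1CCC2=[NH+]CCCN2CC1 | intermediate (not isolated)
24 | (2S,4R,8S)-2,13-diacetoxy-8-angeloyloxy-4-hydroxygermacra-1(10)E,5E,7(11)-trien-12,6-olide (ring-trans C1=C10) | C/C=C(/C)C(=O)O[C@H]1C/C(C)=C/[C@@H](OC(C)=O)C[C@@](C)(O)/C=C2/OC(=O)C(COC(C)=O)=C21 | intermediate
25 | C1-seleninic acid with C10=C14 | C/C=C(/C)C(=O)O[C@H]1CC(=C)C([Se](=O)O)[C@@H](OC(C)=O)C[C@@](C)(O)/C=C2/OC(=O)C(COC(C)=O)=C21 | intermediate (not isolated)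
26 | (2S,4R,8S)-2,13-diacetoxy-8-angeloyloxy-4,14-dihydroxygermacra-1(10)E,5E,7(11)-trien-12,6-olide (CNP0165707.1) | C/C=C(/C)C(=O)O[C@H]1C/C(CO)=C\[C@@H](OC(C)=O)C[C@@](C)(O)/C=C2/OC(=O)C(COC(C)=O)=C21 | target

## Step count and weak points

Total: 16 steps. Longest linear sequence: 15 steps (steps 1–5 and 7–16). Step 6 is a one-step branch whose product is used twice. No protecting group is used apart from the acetal already present in 1.

**Step 14 (key step).**
- What may go wrong: divalent chromium may reduce or open the α,β-epoxy aldehyde before the hindered, tetrasubstituted alkenylchromium reaches it. Oligomerisation may also compete with closure of the strained ring.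
- Fallback: it sets out from 16, so the ring is closed before any epoxide exists. The same nickel/chromium closure on the enal should give the triene lactone F1.
- A Schenck ene reaction of F1 with singlet oxygen (O2, tetraphenylporphyrin, light, CH2Cl2, −78 °C) then abstracts the activated H6 and places oxygen on C4, giving the hydroperoxide F2.
- Reduction of F2 with PPh3 rejoins the route at 24. In this variant the configuration at C4 depends on peripheral attack on the macrocycle and not on a reagent.

**Step 2.**
- What may go wrong: the electrophilic addition to a doubly deactivated alkyne may be slow, and the placement of iodine and bromine may not be uniform. That would spoil the halogen-based selectivity of step 3.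
- Fallback: it sets out from 3 and selects by electronic activation instead. Anti addition of Br2 gives the dibromide F3, and acid hydrolysis gives the dibromo aldehyde F4.
- In F4 the bromide at C11 is β to the aldehyde and should insert palladium first.
- Stille coupling of F4 with (acetoxymethyl)tributylstannane F5, made from 5 and Ac2O, rejoins the route at 8.

**Step 8.**
- What may go wrong: the angeloyl unit may isomerise from Z to E during activation or acylation. Base-induced vinylogous loss of the new C8 ester from the δ-acyloxy enal is also possible.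
- Fallback: it sets out from 8. Step 7 is run with the L-tryptophan-derived catalyst to give the C8 epimer F6.
- A Mitsunobu reaction of F6 with 12 (PPh3, diisopropyl azodicarboxylate, toluene, 0 °C) esterifies with inversion under neutral conditions and rejoins the route at 14.

**Step 15.**
- What may go wrong: the anion may expel the 13-acetate instead of opening the epoxide. Deprotonation at C8 would erode that stereocentre.
- Fallback: it sets out from 22 and replaces the poor alkoxide leaving group by iodide. LiI and AcOH in THF should open the epoxide at the less substituted C5 to give the iodohydrin F7.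
- Et3N at 0 °C then suffices to remove H6 and iodide from F7, which rejoins the route at 24.

**Step 16.**
- What may go wrong: the ene step may be slow because the C2 acetate deactivates C1=C10. Attack at C9 or over-oxidation to the aldehyde may compete.
- Fallback: it sets out from 24. A Schenck ene reaction with singlet oxygen at C1=C10 gives the C1 hydroperoxide with C10=C14, F8, and PPh3 reduces it to the allylic alcohol F9.
- A 1,3-transposition of F9 catalysed by Ph3SiOReO3 moves the oxygen to the primary C14 and restores C1=C10, arriving at 26.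

## Further compounds

F1 | step 14 | (2S,8S)-2,13-diacetoxy-8-angeloyloxygermacra-1(10)E,4E,7(11)-trien-12,6-olide (C6 epimers) | C/C=C(/C)C(=O)O[C@H]1C/C(C)=C/[C@@H](OC(C)=O)C/C(C)=C/C2OC(=O)C(COC(C)=O)=C21
F2 | step 14 | (2S,4R,8S)-2,13-diacetoxy-8-angeloyloxy-4-hydroperoxygermacra-1(10)E,5E,7(11)-trien-12,6-olide | C/C=C(/C)C(=O)O[C@H]1C/C(C)=C/[C@@H](OC(C)=O)C[C@@](C)(OO)/C=C2/OC(=O)C(COC(C)=O)=C21
F3 | step 2 | methyl (E)-2,3-dibromo-4,4-diethoxybut-2-enoate | COC(=O)/C(Br)=C(\Br)C(OCC)OCC
F4 | step 2 | methyl (E)-2,3-dibromo-4-oxobut-2-enoate | COC(=O)/C(Br)=C(\Br)C=O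
F5 | step 2 | (acetoxymethyl)tributylstannane | CCCC[Sn](CCCC)(CCCC)COC(C)=O
F6 | step 8 | methyl (2Z,4R,6E)-2-(acetoxymethyl)-3-bromo-4-hydroxy-6-methyl-8-oxoocta-2,6-dienoate | COC(=O)/C(COC(C)=O)=C(\Br)[C@H](O)C/C(C)=C/C=O
F7 | step 15 | 4-hydroxy-5-iodo lactone from 22 (inversion at C5, C6 epimers) | C/C=C(/C)C(=O)O[C@H]1C/C(C)=C/[C@@H](OC(C)=O)C[C@@](C)(O)[C@@H](I)C2OC(=O)C(COC(C)=O)=C21
F8 | step 16 | 1-hydroperoxy-10(14)-ene isomer of 24 (C1 open) | C/C=C(/C)C(=O)O[C@H]1CC(=C)C(OO)[C@@H](OC(C)=O)C[C@@](C)(O)/C=C2/OC(=O)C(COC(C)=O)=C21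
F9 | step 16 | 1-hydroxy-10(14)-ene isomer of 26 (C1 open) | C/C=C(/C)C(=O)O[C@H]1CC(=C)C(O)[C@@H](OC(C)=O)C[C@@](C)(O)/C=C2/OC(=O)C(COC(C)=O)=C21
A1 | alternative 1 | open-chain E-alkylidene butenolide diene for ring-closing metathesis (C14 as TBS ether) | C/C=C(/C)C(=O)O[C@@H](CC(=C)CO[Si](C)(C)C(C)(C)C)C1=C(COC(C)=O)C(=O)O/C1=C/[C@](C)(O)C[C@H](OC(C)=O)C=C
A2 | alternative 2 | 2-(bromomethyl)acrylate epoxy aldehyde | COC(=O)/C(CBr)=C/[C@@H](OC(=O)/C(C)=C\C)C/C(C)=C/[C@@H](OC(C)=O)C[C@@]1(C)O[C@@H]1C=O
A3 | alternative 2 | α-methylene lactone, 2-acetoxy-8-angeloyloxy-4,5-epoxygermacra-1(10),11(13)-dien-12,6-olide (C6 and C7 open) | C/C=C(/C)C(=O)O[C@H]1C/C(C)=C/[C@@H](OC(C)=O)C[C@@]3(C)O[C@@H]3C2OC(=O)C(=C)C21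
A4 | alternative 3 | (1R,6R)-1-[(Z)-2-(methoxymethoxy)ethenyl]-3-methyl-6-(prop-1-en-2-yl)cyclohex-2-en-1-ol | CC1=C[C@](O)(/C=C\OCOC)[C@H](CC1)C(C)=C
A5 | alternative 3 | 8-(methoxymethoxy)germacra-1(10)E,4Z-dien-6-one | COCO[C@H]1C/C(C)=C/CC/C(C)=C\C(=O)C1
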